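**Strategy.** The route rests on cutting ring C of the upper flavan unit at O1–C2 and C3–C4. The array O1–C8a–C4a–C4 (phenol oxygen, ring A edge, benzylic carbon) is read as an ortho-quinone methide heterodiene and the cis C2–C3 pair as a Z-alkene. One chiral-acid-catalysed inverse-demand oxa-[4+2] cycloaddition between the α-methoxy o-quinone methide of a dibromo-blocked phloroglucinol aldehyde and a (Z)-styryl pinacol boronate should build ring C with C2/C3 cis; boron fixes the regiochemistry and is a latent 3-OH. The C4 methoxy group then serves as leaving group for the 4β→6 Friedel–Crafts union with 8-bromo-perbenzyl EGCG, made from (−)-epigallocatechin. Hydrogenolysis removes benzyl groups and bromines.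

Key step: step 8

Assumption: flavan numbering is used (primed for ring B and for the lower unit where needed). Compounds 14 and 15 are drawn as the expected 3,4-trans C4 epimer; the other C4 epimer would serve equally because step 10 ionises C4. The antipode of the acid catalyst in step 8 is chosen to give the C2/C3 configuration of epigallocatechin, and the geometry drawn for the transient quinone methide 13 is not essential.

Step 1
Reactants: 1 (−)-epigallocatechin (2R,3R)
Product: 2 5,7,3',4',5'-penta-O-benzyl-(−)-epigallocatechin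
Conditions: BnBr (5.3 equiv), K2CO3 (6 equiv), DMF, −10 °C to rt, argon
Reagents that add atoms: benzyl bromide, BrCc1ccccc1
Why: Williamson O-benzylation under carbonate base should alkylate the five phenols only, since the secondary 3-OH is not deprotonated, and the cold, oxygen-free conditions should leave the C2/C3 stereocentres of the chiral-pool unit untouched.

Step 2
Reactants: 2 5,7,3',4',5'-penta-O-benzyl-(−)-epigallocatechin; 3 3,4,5-tris(benzyloxy)benzoic acid (1.3 equiv)
Product: 4 octa-O-benzyl-EGCG
Conditions: DCC (1.5 equiv), DMAP (0.2 equiv), CH2Cl2, 0 °C to rt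
Reagents that add atoms: none
Why: Steglich esterification should acylate the secondary 3-OH through the acylpyridinium of the protected gallic acid without breaking any bond at C2 or C3, so the 2R,3R configuration is retained.

Step 3
Reactants: 4 octa-O-benzyl-EGCG
Product: 5 8-bromo-octa-O-benzyl-EGCG
Conditions: NBS (1.05 equiv), CH2Cl2, −78 to 0 °C
Reagents that add atoms: N-bromosuccinimide, O=C1CCC(=O)N1Br
Why: Electrophilic aromatic bromination should go to the phloroglucinol-type ring A, the most electron-rich ring, and there to C8, the position that reacts first in 5,7-di-O-benzyl flavans; the bromine later forces coupling to C6.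

Step 4
Reactants: 6 2,4,6-trihydroxybenzaldehyde
Product: 7 2,4-bis(benzyloxy)-6-hydroxybenzaldehyde
Conditions: BnBr (2.05 equiv), K2CO3 (2.1 equiv), DMF, 0 °C to rt
Reagents that add atoms: benzyl bromide, BrCc1ccccc1
Why: Williamson etherification should alkylate the para OH and one ortho OH, while the second ortho OH is deactivated by its hydrogen bond to the formyl group.

Step 5
Reactants: 7 2,4-bis(benzyloxy)-6-hydroxybenzaldehyde
Product: 8 4,6-bis(benzyloxy)-3,5-dibromo-2-hydroxybenzaldehyde
Conditions: NBS (2.1 equiv), MeCN, 0 °C to rt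
Reagents that add atoms: N-bromosuccinimide, O=C1CCC(=O)N1Br
Why: Electrophilic aromatic bromination should fill both remaining ring positions, each ortho/para to three oxygens; the bromines block Friedel–Crafts self-condensation of ring A in steps 8 and 10.

Step 6
Reactants: 9 3,4,5-tris(benzyloxy)benzaldehyde
Product: 10 1,2,3-tris(benzyloxy)-5-ethynylbenzene
Conditions: dimethyl (1-diazo-2-oxopropyl)phosphonate, K2CO3, MeOH/THF, rt
Reagents that add atoms: Ohira–Bestmann reagent, CC(=O)C(=[N+]=[N-])P(=O)(OC)OC
Why: Seyferth–Gilbert homologation in its Ohira–Bestmann form should convert the non-enolisable aryl aldehyde into the terminal alkyne under mild carbonate conditions.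

Step 7
Reactants: 10 1,2,3-tris(benzyloxy)-5-ethynylbenzene
Product: 11 (Z)-2-{2-[3,4,5-tris(benzyloxy)phenyl]ethenyl}-4,4,5,5-tetramethyl-1,3,2-dioxaborolane
Conditions: HBpin (1 equiv), alkyne 10 (1.2 equiv), [Rh(cod)Cl]2 (1.5 mol %), P(iPr)3 (6 mol %), Et3N, cyclohexane, rt
Reagents that add atoms: pinacolborane, CC1(C)OBOC1(C)C
Why: Rhodium-catalysed formal trans-hydroboration of a terminal alkyne through a rhodium vinylidene should deliver the anti-Markovnikov alkenyl boronate with Z geometry (aryl and boron cis).

Step 8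
Reactants: 8 4,6-bis(benzyloxy)-3,5-dibromo-2-hydroxybenzaldehyde; 11 (Z)-alkenyl pinacol boronate (2 equiv)
Product: 14 pinacol [(2S,3R,4R)-5,7-bis(benzyloxy)-6,8-dibromo-4-methoxy-2-(3,4,5-tris(benzyloxy)phenyl)chroman-3-yl]boronate, via dimethyl acetal 12 (not isolated), via methoxy o-quinone methide 13 (not isolated)
Conditions: HC(OMe)3 (5 equiv), Amberlyst-15, CH2Cl2, rt, filter and concentrate; then 11, 3,3'-bis(2,4,6-triisopropylphenyl)-BINOL N-triflylphosphoramide (10 mol %, whichever antipode leads to the 2S,3R adduct), 5 Å MS, CH2Cl2, −60 to −20 °C, Et3N quench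
Reagents that add atoms: trimethyl orthoformate, COC(OC)OC
Why: Proposed new method: acetal 12 should lose methanol under the chiral acid to give the α-methoxy o-quinone methide 13 (its O-protonated form is a 2-hydroxybenzylic oxocarbenium ion held to the chiral phosphoramide anion through the phenolic OH), and this heterodiene O1=C8a–C4a=C4 should add across the Z-alkene of 11 in a concerted but asynchronous inverse-electron-demand oxa-[4+2] cycloaddition, C4–C3 bonding leading and O1–C2 closing ring C; the closest known reactions are the acid-catalysed chroman syntheses from salicylaldehyde acetals with styrenes or vinyl ethers, including chiral Brønsted acid versions, but an alkenyl boronate that keeps its boron has not been used as the 2π partner. Regiochemistry follows from charge development: positive charge builds at benzylic C2, stabilised by the trialkoxyphenyl ring and by σ(C–B) hyperconjugation, and never α to boron. Ring C closes in the [4+2] mode (in the stepwise limit, six-membered closure of the phenolic oxygen onto the C2 benzylic cation, which should be faster than loss of boron). Suprafacial addition transfers the Z geometry into the 2,3-cis relationship of aryl and boron, and the chiral counteranion selects the alkene face and so the absolute configuration at C2 and C3; the C4 methoxy centre is expected trans to boron but need not be controlled because step 10 ionises it. The step needs chemoselectivity for the weakly nucleophilic alkene over arene nucleophiles, secured by the two bromines that block C6 and C8 of ring A and retard re-ionisation of the product, and it needs mild acid at low temperature so that 14 does not lose methanol and boron by β-elimination.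

Step 9
Reactants: 14 3-boryl-4-methoxyflavan
Product: 15 5,7,3',4',5'-penta-O-benzyl-6,8-dibromo-4β-methoxy-epigallocatechin (2R,3R,4S)
Conditions: H2O2 (30 %), NaOH (aq), THF, 0 °C, short reaction time
Reagents that add atoms: hydrogen peroxide, OO
Why: Alkaline peroxide oxidation of the secondary alkyl boronate proceeds by 1,2-migration of C3 from boron to oxygen with retention, so the 3-OH should stand cis to the C2 aryl group as in epigallocatechin.

Step 10
Reactants: 15 4β-methoxy dibromo upper unit; 5 8-bromo-octa-O-benzyl-EGCG (1.5 equiv)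
Product: 16 [5,7,3',4',5'-penta-O-benzyl-6,8-dibromo-epigallocatechin]-(4β→6)-[8-bromo-octa-O-benzyl-epigallocatechin 3-O-gallate]
Conditions: TMSOTf (20 mol %), CH2Cl2, −78 to −40 °C, NaHCO3 quench
Reagents that add atoms: none
Why: Lewis-acid-catalysed Friedel–Crafts coupling of a flavan-4-yl cation (the standard proanthocyanidin bond formation) should ionise the C4 methoxy group and let C6 of 5 (C8 is brominated) attack anti to the 3-OH, which sets C4 as the 3,4-trans (4β) centre whatever the C4 configuration of 15.

Step 11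
Reactants: 16 protected tribromo dimer
Product: 17 epigallocatechin-(4β→6)-epigallocatechin 3-O-gallate (target; upper unit 2R,3R,4S, lower unit 2R,3R)
Conditions: H2 (1 atm), Pd(OH)2/C, Et3N (3.3 equiv), THF/MeOH/H2O, rt; filtration under argon, Sephadex LH-20, lyophilisation
Reagents that add atoms: none
Why: Catalytic hydrogenolysis should cleave the thirteen benzyl ethers and the three aryl C–Br bonds in one operation while triethylamine buffers the HBr, so the acid-labile interflavan bond and the gallate ester survive.

**Compound list**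

1 | (−)-epigallocatechin (2R,3R) | O[C@@H]1Cc2c(O)cc(O)cc2O[C@@H]1c1cc(O)c(O)c(O)c1 | starting material
2 | 5,7,3',4',5'-penta-O-benzyl-(−)-epigallocatechin | O[C@@H]1Cc2c(OCc3ccccc3)cc(OCc3ccccc3)cc2O[C@@H]1c1cc(OCc2ccccc2)c(OCc2ccccc2)c(OCc2ccccc2)c1 | intermediate
3 | 3,4,5-tris(benzyloxy)benzoic acid | OC(=O)c1cc(OCc2ccccc2)c(OCc2ccccc2)c(OCc2ccccc2)c1 | starting material
4 | octa-O-benzyl-EGCG | O=C(O[C@@H]1Cc2c(OCc3ccccc3)cc(OCc3ccccc3)cc2O[C@@H]1c1cc(OCc2ccccc2)c(OCc2ccccc2)c(OCc2ccccc2)c1)c1cc(OCc2ccccc2)c(OCc2ccccc2)c(OCc2ccccc2)c1 | intermediate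
5 | 8-bromo-octa-O-benzyl-EGCG | O=C(O[C@@H]1Cc2c(OCc3ccccc3)cc(OCc3ccccc3)c(Br)c2O[C@@H]1c1cc(OCc2ccccc2)c(OCc2ccccc2)c(OCc2ccccc2)c1)c1cc(OCc2ccccc2)c(OCc2ccccc2)c(OCc2ccccc2)c1 | intermediate
6 | 2,4,6-trihydroxybenzaldehyde | O=Cc1c(O)cc(O)cc1O | starting material
7 | 2,4-bis(benzyloxy)-6-hydroxybenzaldehyde | O=Cc1c(O)cc(OCc2ccccc2)cc1OCc1ccccc1 | intermediate
8 | 4,6-bis(benzyloxy)-3,5-dibromo-2-hydroxybenzaldehyde | O=Cc1c(O)c(Br)c(OCc2ccccc2)c(Br)c1OCc1ccccc1 | intermediate
9 | 3,4,5-tris(benzyloxy)benzaldehyde | O=Cc1cc(OCc2ccccc2)c(OCc2ccccc2)c(OCc2ccccc2)c1 | starting material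
10 | 1,2,3-tris(benzyloxy)-5-ethynylbenzene | C#Cc1cc(OCc2ccccc2)c(OCc2ccccc2)c(OCc2ccccc2)c1 | intermediate
11 | (Z)-2-{2-[3,4,5-tris(benzyloxy)phenyl]ethenyl}-4,4,5,5-tetramethyl-1,3,2-dioxaborolane | CC1(C)OB(/C=C\c2cc(OCc3ccccc3)c(OCc3ccccc3)c(OCc3ccccc3)c2)OC1(C)C | intermediate
12 | 3,5-bis(benzyloxy)-2,4-dibromo-6-(dimethoxymethyl)phenol | COC(OC)c1c(O)c(Br)c(OCc2ccccc2)c(Br)c1OCc1ccccc1 | intermediate (not isolated)
13 | (E)-3,5-bis(benzyloxy)-2,4-dibromo-6-(methoxymethylidene)cyclohexa-2,4-dien-1-one | CO/C=C1/C(=O)C(Br)=C(OCc2ccccc2)C(Br)=C1OCc1ccccc1 | intermediate (not isolated)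
14 | pinacol [(2S,3R,4R)-5,7-bis(benzyloxy)-6,8-dibromo-4-methoxy-2-(3,4,5-tris(benzyloxy)phenyl)chroman-3-yl]boronate (2,3-cis, 3,4-trans; boron where 15 carries its 3-OH) | CO[C@H]1c2c(OCc3ccccc3)c(Br)c(OCc3ccccc3)c(Br)c2O[C@H](c2cc(OCc3ccccc3)c(OCc3ccccc3)c(OCc3ccccc3)c2)[C@@H]1B1OC(C)(C)C(C)(C)O1 | intermediate
15 | 5,7,3',4',5'-penta-O-benzyl-6,8-dibromo-4β-methoxy-epigallocatechin (2R,3R,4S) | CO[C@H]1c2c(OCc3ccccc3)c(Br)c(OCc3ccccc3)c(Br)c2O[C@H](c2cc(OCc3ccccc3)c(OCc3ccccc3)c(OCc3ccccc3)c2)[C@@H]1O | intermediate
16 | [penta-O-benzyl-6,8-dibromo-epigallocatechin]-(4β→6)-[8-bromo-octa-O-benzyl-epigallocatechin 3-O-gallate] | O=C(O[C@@H]1Cc2c(c(Br)c(OCc3ccccc3)c([C@H]4c5c(OCc6ccccc6)c(Br)c(OCc6ccccc6)c(Br)c5O[C@H](c5cc(OCc6ccccc6)c(OCc6ccccc6)c(OCc6ccccc6)c5)[C@@H]4O)c2OCc2ccccc2)O[C@@H]1c1cc(OCc2ccccc2)c(OCc2ccccc2)c(OCc2ccccc2)c1)c1cc(OCc2ccccc2)c(OCc2ccccc2)c(OCc2ccccc2)c1 | intermediate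
17 | epigallocatechin-(4β→6)-epigallocatechin 3-O-gallate | O=C(O[C@@H]1Cc2c(cc(O)c([C@H]3c4c(O)cc(O)cc4O[C@H](c4cc(O)c(O)c(O)c4)[C@@H]3O)c2O)O[C@@H]1c1cc(O)c(O)c(O)c1)c1cc(O)c(O)c(O)c1 | target

**Step count.** Total: 11 steps. Longest linear sequence: 6 steps (steps 6, 7, 8, 9, 10, 11 from 9; equally steps 4, 5, 8, 9, 10, 11 from 6).

**Steps most likely to fail**

Step 8 (proposed new method). Three processes may defeat it:
- The Z-alkenyl boronate may be too weak a nucleophile, so the quinone methide decays before it is trapped.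
- Boron may be lost, either from the C2 cation (alkenyl transfer) or by β-elimination of methanol and boron from 14.
- Control of the alkene face may be incomplete, because the chiral anion has to fix both the heterodiene face and the endo/exo orientation.

The fallback uses known chemistry only and gives up the de novo ring construction. It sets out from 2: benzylic oxidation with DDQ in CH2Cl2/MeOH should give 5,7,3',4',5'-penta-O-benzyl-4β-methoxy-epigallocatechin F1, the methanol entering trans to the 3-OH. Bromination of C6 and C8 with NBS (2 equiv) comes back to the route at 15.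

Step 10. Ionisation may be sluggish because the C5 benzyloxy/C6 bromine pair shields C4. Elimination to the flav-3-ene, incomplete 3,4-trans selectivity or acid-induced scrambling of the new interflavan bond may also occur. The fallback changes the leaving group and the mode of activation. It sets out from 15: acid-catalysed thiolysis with benzyl mercaptan (BF3·OEt2, CH2Cl2, −40 °C) should give 5,7,3',4',5'-penta-O-benzyl-4β-benzylsulfanyl-6,8-dibromo-epigallocatechin F2. Thiophilic activation with AgBF4 (THF, 0 °C) in the presence of 5 should form the 4β→6 bond under non-protic conditions and come back to the route at 16.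

Step 7. Z-selectivity may erode through rhodium-mediated isomerisation to the E boronate, and the alkyne may dimerise. The fallback replaces trans-hydroboration by cis-reduction of an alkynyl boronate. It sets out from 10: deprotonation with n-BuLi and trapping with 2-isopropoxy-4,4,5,5-tetramethyl-1,3,2-dioxaborolane should give 2-{[3,4,5-tris(benzyloxy)phenyl]ethynyl}-4,4,5,5-tetramethyl-1,3,2-dioxaborolane F3. Hydrozirconation with Cp2Zr(H)Cl followed by protonolysis with water should give the Z-alkenyl boronate and come back to the route at 11.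

Further compounds
F1 | step 8 | 5,7,3',4',5'-penta-O-benzyl-4β-methoxy-epigallocatechin | CO[C@H]1c2c(OCc3ccccc3)cc(OCc3ccccc3)cc2O[C@H](c2cc(OCc3ccccc3)c(OCc3ccccc3)c(OCc3ccccc3)c2)[C@@H]1O
F2 | step 10 | 5,7,3',4',5'-penta-O-benzyl-4β-benzylsulfanyl-6,8-dibromo-epigallocatechin | C(S[C@H]1c2c(OCc3ccccc3)c(Br)c(OCc3ccccc3)c(Br)c2O[C@H](c2cc(OCc3ccccc3)c(OCc3ccccc3)c(OCc3ccccc3)c2)[C@@H]1O)c1ccccc1
F3 | step 7 | 2-{[3,4,5-tris(benzyloxy)phenyl]ethynyl}-4,4,5,5-tetramethyl-1,3,2-dioxaborolane | CC1(C)OB(C#Cc2cc(OCc3ccccc3)c(OCc3ccccc3)c(OCc3ccccc3)c2)OC1(C)C
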